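(Readings and results are calculated on assumed constants; scatter was added.)

The constants are not given, so get them from the readings, and work with the fraction of D left, not with the Q made.

| setting | epsilon | alpha | noon | dawn |
|---|---|---|---|---|
| D | 0.40 M | 0.40 M | 0.40 M | 0.40 M |
| J | 0.40 M | 0.40 M | 0.40 M | 0.40 M |
| L | 1.2 M | 1.2 M | 1.20 M | 1.20 M |
| E | 22 mM | 43 mM | 40 mM | 12 mM |
| remark | run made earlier | run made earlier |  |  |
| time |  |  | 10 min | 10 min |

| run | time / min | Q / % | D / % |
|---|---|---|---|
| epsilon | 0.833 | 1.2 | 48.7 |
| epsilon | 1.50 | 2.2 | 47.0 |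
| epsilon | 3.00 | 5.0 | 45.0 |
| epsilon | 5.00 | 8.0 | 42.3 |
| epsilon | 10.0 | 14.4 | 35.6 |
| alpha | 0.833 | 2.2 | 47.9 |
| alpha | 2.50 | 6.8 | 43.4 |
| alpha | 5.00 | 11.3 | 38.0 |
| alpha | 8.00 | 17.1 | 33.6 |
| alpha | 10.0 | 19.5 | 30.6 |

(standard deviation of a reading: 0.3 percentage points)

- E is single-handed; D and J are mirror images of each other, charged as a racemate, each of them at the stated concentration
- what may be going on: L + E + D -> E + Q; L + E + J -> E + X; D <-> J; 2 E <-> G

- the flask that ends with the higher amount of Q, in percent of the D and J together charged, or "neither" when 2 percentage points or less lies between them (noon / dawn / neither)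
- final Q, as a percentage of the D and J together charged, in noon
- final Q, as a percentage of the D and J together charged, in dawn

At the last reading, D and Q add up to 50.0% in epsilon and 50.1% in alpha, about half of the charge. So in these runs D left tells Q made: leave J and X out of the reckoning. Define k, the pseudo-first-order rate constant of D, as the logarithm of (D charged / D left), divided by the time.

epsilon: k = 0.0340 min⁻¹

alpha: k = 0.0491 min⁻¹

The E charge went up by a factor of 1.95 and k by 1.44, which points to part of E sitting as G. Take the order in E as n, the ratio of the two logarithms: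

n = 0.550

Two rates now carry the question. Scale each from the nearer run. The second is k(dawn), the rate constant of D at dawn's charges:

k(noon) = 0.0472 min⁻¹

k(dawn) = 0.0243 min⁻¹

Q is half the charge times the fraction of D gone:

noon: 18.8%

dawn: 10.8%

By this reckoning noon ends higher by 8 percentage points, more than the margin.

The forecast, reading “an active monomer in equilibrium with an inactive dimer G”, names noon, with 19.3% in noon and 10.3% in dawn, close to these figures but not equal to them.

The flasks give 19.1% in noon and 10.5% in dawn, so noon ends higher.

    L + E + D → E + Q (k = 0.0530 M⁻² s⁻¹)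
    L + E + J → E + X (k = 0.0320 M⁻² s⁻¹)
    D ⇌ J (k = 1.90 × 10⁻⁴ s⁻¹)
    2 E ⇌ G, settled at all times (K = 64.0 M⁻¹)

Reckon k back from the final Q: dawn gives 0.0235 min⁻¹ against the reckoned 0.0243 min⁻¹, and noon gives 2.05 times that k, while the E charges stand in a ratio of 3.33 and the E free at the end, 14.2 mM in noon and 6.53 mM in dawn, in a ratio of 2.17. Carry k(dawn) to dawn's neighbour with 2.0 M of L, scaling it by the L charge: that gives 16.7%, and the neighbour holds 16.2% of Q.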